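Both prenyl C–C bonds (C6–CH2 on ring A, C5'–CH2 on ring B) are disconnected back to aryl 1,1-dimethylallyl ethers at O5 and O4'. O5 has C6 as its only unsubstituted ortho carbon (C4a is the ring fusion) and O4' has only C5' (C3' carries oxygen). One double aromatic Claisen rearrangement therefore places both linear prenyl groups regiospecifically and frees the 5- and 4'-hydroxyls. Its precursor is the (2S)-flavanone bearing the two tertiary allyl ethers and MOM ethers at O7 and O3'. It is assembled by asymmetric conjugate addition of a ring B boronic acid to a ring A chromone, after both alkynes have been reduced.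

Key step: step 11

Assumption: the (S)-antipode of the biaryl diphosphine in step 10 is taken to deliver the aryl group to the C2 face that gives the 2S flavanone, by analogy with its sense of addition to cyclohex-2-enone; should a first run show the opposite sense, the (R)-ligand is used with no other change. 3-Chloro-3-methylbut-1-yne (3) is taken as a commercial reagent.

Step 1
Reactants: 1 2,4,6-trihydroxyacetophenone
Product: 2 1-[2,6-dihydroxy-4-(methoxymethoxy)phenyl]ethanone
Conditions: MOMCl (1.05 equiv), i-Pr2NEt (1.1 equiv), THF, 0 °C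
Reagents that add atoms: chloromethyl methyl ether (MOMCl), COCCl
Why: The 4-hydroxyl, para to the acetyl group and unable to hydrogen-bond to it, is the most acidic and most nucleophilic of the three, so one equivalent of MOMCl with a hindered amine should etherify it selectively (Williamson-type O-alkylation).

Step 2
Reactants: 2 1-[2,6-dihydroxy-4-(methoxymethoxy)phenyl]ethanone; 3 3-chloro-3-methylbut-1-yne
Product: 4 1-[2-hydroxy-4-(methoxymethoxy)-6-(2-methylbut-3-yn-2-yloxy)phenyl]ethanone
Conditions: 3 (1.3 equiv), DBU (1.4 equiv), CuCl2·2H2O (1 mol %), MeCN, 0 °C → rt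
Reagents that add atoms: none
Why: Copper-catalysed propargylic substitution of the tertiary chloride by the phenoxide (through a copper allenylidene) etherifies the ortho hydroxyl that is not tied up in the hydrogen bond to the carbonyl, and the remaining, strongly chelated hydroxyl should resist a second alkylation.

Step 3
Reactants: 4 1-[2-hydroxy-4-(methoxymethoxy)-6-(2-methylbut-3-yn-2-yloxy)phenyl]ethanone
Product: 6 7-(methoxymethoxy)-5-(2-methylbut-3-yn-2-yloxy)-4H-chromen-4-one, via enaminone 5 (not isolated)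
Conditions: Me2NCH(OMe)2 (3 equiv), PhMe, 85 °C; concentrate; then AcOH/CH2Cl2, 40 °C
Reagents that add atoms: N,N-dimethylformamide dimethyl acetal, COC(OC)N(C)C
Why: Condensation of the methyl ketone with the amide acetal gives the enaminone, and weak acid triggers addition of the chelated phenol to the β-carbon with loss of dimethylamine (enaminone route to chromones), conditions mild enough for the MOM and tertiary propargyl ethers and well below the temperature at which aryl propargyl ethers rearrange.

Step 4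
Reactants: 6 7-(methoxymethoxy)-5-(2-methylbut-3-yn-2-yloxy)-4H-chromen-4-one
Product: 7 7-(methoxymethoxy)-5-(2-methylbut-3-en-2-yloxy)-4H-chromen-4-one
Conditions: H2 (1 atm), Pd/CaCO3 poisoned with Pb(OAc)2 (Lindlar catalyst), quinoline, EtOAc, rt
Reagents that add atoms: none
Why: Lindlar semi-hydrogenation should stop at the terminal alkene and leave the vinylogous-ester C2=C3 bond of the chromone untouched; the alkyne is removed at this stage because the arylrhodium species of step 10 would add to it.

Step 5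
Reactants: 8 5-bromosalicylaldehyde; 3 3-chloro-3-methylbut-1-yne
Product: 9 5-bromo-2-(2-methylbut-3-yn-2-yloxy)benzaldehyde
Conditions: 3 (1.3 equiv), DBU (1.4 equiv), CuCl2·2H2O (1 mol %), MeCN, 0 °C
Reagents that add atoms: none
Why: The same copper-catalysed propargylic etherification applies, since the acidic ortho-formyl phenol is fully deprotonated by DBU and the aldehyde, lacking α-hydrogens, tolerates the base at 0 °C.

Step 6
Reactants: 9 5-bromo-2-(2-methylbut-3-yn-2-yloxy)benzaldehyde
Product: 11 5-bromo-2-(2-methylbut-3-yn-2-yloxy)phenol, via aryl formate 10 (not isolated)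
Conditions: mCPBA (1.3 equiv), CH2Cl2, 0 °C → rt; aq NaHCO3 wash; then K2CO3 (0.2 equiv), MeOH, rt
Reagents that add atoms: meta-chloroperoxybenzoic acid (mCPBA), OOC(=O)c1cccc(Cl)c1
Why: Baeyer–Villiger oxidation of an ortho-alkoxybenzaldehyde proceeds with migration of the electron-rich aryl group to give the formate (a Dakin-type outcome), which mild methanolysis cleaves; the terminal alkyne is inert to the peracid, which is why oxidation precedes semi-hydrogenation.

Step 7
Reactants: 11 5-bromo-2-(2-methylbut-3-yn-2-yloxy)phenol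
Product: 12 4-bromo-2-(methoxymethoxy)-1-(2-methylbut-3-yn-2-yloxy)benzene
Conditions: MOMCl (1.5 equiv), i-Pr2NEt (2 equiv), CH2Cl2, 0 °C → rt
Reagents that add atoms: chloromethyl methyl ether (MOMCl), COCCl
Why: Standard O-alkylation of a free phenol with MOMCl and a hindered amine base gives the acetal-type ether, which will withstand the organolithium and the aqueous rhodium step.

Step 8
Reactants: 12 4-bromo-2-(methoxymethoxy)-1-(2-methylbut-3-yn-2-yloxy)benzene
Product: 13 4-bromo-2-(methoxymethoxy)-1-(2-methylbut-3-en-2-yloxy)benzene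
Conditions: H2 (1 atm), Pd/CaCO3 poisoned with Pb(OAc)2 (Lindlar catalyst), quinoline, EtOAc, rt
Reagents that add atoms: none
Why: Lindlar semi-hydrogenation reduces the terminal alkyne to the vinyl group, the poisoned catalyst should leave the aryl bromide intact, and removing the acidic alkyne C–H makes the following lithiation clean.

Step 9
Reactants: 13 4-bromo-2-(methoxymethoxy)-1-(2-methylbut-3-en-2-yloxy)benzene
Product: 16 [3-(methoxymethoxy)-4-(2-methylbut-3-en-2-yloxy)phenyl]boronic acid, via aryllithium 14 (not isolated), via lithium triisopropoxyborate 15 (not isolated)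
Conditions: n-BuLi (1.05 equiv), THF, −78 °C; B(Oi-Pr)3 (1.5 equiv), −78 → 0 °C; H2O (pH 7 buffer)
Reagents that add atoms: triisopropyl borate, CC(C)OB(OC(C)C)OC(C)C; water, O
Why: Bromine–lithium exchange at −78 °C outpaces ortho-metalation and any attack on the ethers, and borate trapping followed by neutral hydrolysis gives the boronic acid without exposing the MOM or tertiary allyl ether to acid.

Step 10
Reactants: 7 7-(methoxymethoxy)-5-(2-methylbut-3-en-2-yloxy)-4H-chromen-4-one; 16 [3-(methoxymethoxy)-4-(2-methylbut-3-en-2-yloxy)phenyl]boronic acid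
Product: 17 (2S)-7-(methoxymethoxy)-2-[3-(methoxymethoxy)-4-(2-methylbut-3-en-2-yloxy)phenyl]-5-(2-methylbut-3-en-2-yloxy)-2,3-dihydro-4H-chromen-4-one
Conditions: 16 (2.5 equiv), [RhOH(cod)]2 (2.5 mol %), (S)-MeO-F12-BIPHEP [(S)-(6,6'-dimethoxybiphenyl-2,2'-diyl)bis[bis(3,4,5-trifluorophenyl)phosphine], 5.5 mol %], CH2Cl2/H2O (10:1), 20 °C
Reagents that add atoms: none
Why: In this rhodium-catalysed asymmetric conjugate addition (Hayashi–Miyaura reaction), transmetalation gives an aryl complex of monovalent rhodium that inserts the chromone C2=C3 bond on one enantioface inside the pocket of the electron-poor (S)-diphosphine, setting C2 as S, and hydrolysis of the rhodium enolate releases the flavanone; at 20 °C the tertiary allyl ethers should neither rearrange nor be carbometalated and the product ketone should not be attacked.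

Step 11
Reactants: 17 (2S)-7-(methoxymethoxy)-2-[3-(methoxymethoxy)-4-(2-methylbut-3-en-2-yloxy)phenyl]-5-(2-methylbut-3-en-2-yloxy)-2,3-dihydro-4H-chromen-4-one
Product: 18 (2S)-5-hydroxy-2-[4-hydroxy-3-(methoxymethoxy)-5-(3-methylbut-2-en-1-yl)phenyl]-7-(methoxymethoxy)-6-(3-methylbut-2-en-1-yl)-2,3-dihydro-4H-chromen-4-one
Conditions: Eu(fod)3 [tris(6,6,7,7,8,8,8-heptafluoro-2,2-dimethyl-3,5-octanedionato)europium, 10 mol %], PhMe, 100 °C
Reagents that add atoms: none
Why: Each tertiary allyl aryl ether undergoes a concerted [3,3]-sigmatropic shift through a chair-like six-membered transition state in which the O–C(Me)2 bond breaks as the terminal CH2 bonds to the free ortho carbon, and the resulting cyclohexadienones tautomerise to phenols; this is the aromatic Claisen rearrangement of aryl 1,1-dimethylallyl ethers to ortho-prenylphenols, known for flavonoid 5-O-allyl ethers under catalysis by trivalent europium held between O5 and the C4 carbonyl. No ring is closed and no stereocentre is formed; allylic transposition alone turns each branched ether into a linear prenyl group. The step needs ortho regioselectivity on both rings, and the substrate supplies it: O5 can deliver only to C6 because C4a is fully substituted, and O4' only to C5' because C3' carries the MOM-protected oxygen. A further Cope shift from C6 to C8 would have to build a congested reverse-prenyl group and should be outrun by enolisation to the phenol, which the 5-OH···O=C4 hydrogen bond stabilises. The medium is neutral and the temperature moderate, so the MOM ethers and the C2 centre set in step 10 should persist.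

Step 12
Reactants: 18 (2S)-5-hydroxy-2-[4-hydroxy-3-(methoxymethoxy)-5-(3-methylbut-2-en-1-yl)phenyl]-7-(methoxymethoxy)-6-(3-methylbut-2-en-1-yl)-2,3-dihydro-4H-chromen-4-one
Product: 19 (2S)-2-[3,4-dihydroxy-5-(3-methylbut-2-en-1-yl)phenyl]-5,7-dihydroxy-6-(3-methylbut-2-en-1-yl)-2,3-dihydro-4H-chromen-4-one
Conditions: 3 M aq HCl/MeOH (1:5), 40 °C
Reagents that add atoms: none
Why: Acid-catalysed acetal exchange with methanol removes both MOM groups as dimethoxymethane, and dilute acid at 40 °C should be too mild to cyclise the ortho-prenylphenols to chromans or to open the pyranone ring, so C2 stays S.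

Compound list
1 | 2,4,6-trihydroxyacetophenone | CC(=O)c1c(O)cc(O)cc1O | starting material
2 | 1-[2,6-dihydroxy-4-(methoxymethoxy)phenyl]ethanone | CC(=O)c1c(O)cc(OCOC)cc1O | intermediate
3 | 3-chloro-3-methylbut-1-yne | CC(C)(Cl)C#C | starting material
4 | 1-[2-hydroxy-4-(methoxymethoxy)-6-(2-methylbut-3-yn-2-yloxy)phenyl]ethanone | CC(=O)c1c(O)cc(OCOC)cc1OC(C)(C)C#C | intermediate
5 | (E)-3-(dimethylamino)-1-[2-hydroxy-4-(methoxymethoxy)-6-(2-methylbut-3-yn-2-yloxy)phenyl]prop-2-en-1-one (enaminone, not isolated) | CN(C)/C=C/C(=O)c1c(O)cc(OCOC)cc1OC(C)(C)C#C | intermediate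
6 | 7-(methoxymethoxy)-5-(2-methylbut-3-yn-2-yloxy)-4H-chromen-4-one | O=c1ccoc2cc(OCOC)cc(OC(C)(C)C#C)c12 | intermediate
7 | 7-(methoxymethoxy)-5-(2-methylbut-3-en-2-yloxy)-4H-chromen-4-one | O=c1ccoc2cc(OCOC)cc(OC(C)(C)C=C)c12 | intermediate
8 | 5-bromosalicylaldehyde (5-bromo-2-hydroxybenzaldehyde) | O=Cc1cc(Br)ccc1O | starting material
9 | 5-bromo-2-(2-methylbut-3-yn-2-yloxy)benzaldehyde | O=Cc1cc(Br)ccc1OC(C)(C)C#C | intermediate
10 | 5-bromo-2-(2-methylbut-3-yn-2-yloxy)phenyl formate (not isolated) | O=COc1cc(Br)ccc1OC(C)(C)C#C | intermediate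
11 | 5-bromo-2-(2-methylbut-3-yn-2-yloxy)phenol | Oc1cc(Br)ccc1OC(C)(C)C#C | intermediate
12 | 4-bromo-2-(methoxymethoxy)-1-(2-methylbut-3-yn-2-yloxy)benzene | COCOc1cc(Br)ccc1OC(C)(C)C#C | intermediate
13 | 4-bromo-2-(methoxymethoxy)-1-(2-methylbut-3-en-2-yloxy)benzene | COCOc1cc(Br)ccc1OC(C)(C)C=C | intermediate
14 | [3-(methoxymethoxy)-4-(2-methylbut-3-en-2-yloxy)phenyl]lithium (not isolated) | [Li]c1ccc(OC(C)(C)C=C)c(OCOC)c1 | intermediate
15 | lithium triisopropoxy[3-(methoxymethoxy)-4-(2-methylbut-3-en-2-yloxy)phenyl]borate (not isolated) | [Li+].CC(C)O[B-](OC(C)C)(OC(C)C)c1ccc(OC(C)(C)C=C)c(OCOC)c1 | intermediate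
16 | [3-(methoxymethoxy)-4-(2-methylbut-3-en-2-yloxy)phenyl]boronic acid | OB(O)c1ccc(OC(C)(C)C=C)c(OCOC)c1 | intermediate
17 | (2S)-7-(methoxymethoxy)-2-[3-(methoxymethoxy)-4-(2-methylbut-3-en-2-yloxy)phenyl]-5-(2-methylbut-3-en-2-yloxy)-2,3-dihydro-4H-chromen-4-one | C=CC(C)(C)Oc1ccc([C@@H]2CC(=O)c3c(cc(OCOC)cc3OC(C)(C)C=C)O2)cc1OCOC | intermediate
18 | (2S)-5-hydroxy-2-[4-hydroxy-3-(methoxymethoxy)-5-(3-methylbut-2-en-1-yl)phenyl]-7-(methoxymethoxy)-6-(3-methylbut-2-en-1-yl)-2,3-dihydro-4H-chromen-4-one | CC(C)=CCc1cc([C@@H]2CC(=O)c3c(cc(OCOC)c(CC=C(C)C)c3O)O2)cc(OCOC)c1O | intermediate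
19 | (2S)-2-[3,4-dihydroxy-5-(3-methylbut-2-en-1-yl)phenyl]-5,7-dihydroxy-6-(3-methylbut-2-en-1-yl)-2,3-dihydro-4H-chromen-4-one | CC(C)=CCc1cc([C@@H]2CC(=O)c3c(cc(O)c(CC=C(C)C)c3O)O2)cc(O)c1O | target

Total step count: 12.
Longest linear sequence: 8 steps (steps 5–12, from 8); the ring A branch (steps 1–4) joins at step 10.

Steps most likely to fail

Step 11. The ring B ether lacks the carbonyl chelation that activates the ring A ether. It may therefore need a temperature at which the pyranone ring opens reversibly and C2 loses configuration, or at which the tertiary C–O bonds ionise with loss of isoprene. The fallback sets out from chromone 7 and bromide 13, carries out both rearrangements before C2 exists, and returns at target 19. Heating 7 (Eu(fod)3, PhMe, 100 °C) should give 5-hydroxy-7-(methoxymethoxy)-6-(3-methylbut-2-en-1-yl)-4H-chromen-4-one F1, whose chelated hydroxyl is etherified (NaH, MOMCl, DMF) to 5,7-bis(methoxymethoxy)-6-(3-methylbut-2-en-1-yl)-4H-chromen-4-one F2. Heating 13 in N,N-diethylaniline should give 4-bromo-2-(methoxymethoxy)-6-(3-methylbut-2-en-1-yl)phenol F3. MOM protection then gives 5-bromo-1,2-bis(methoxymethoxy)-3-(3-methylbut-2-en-1-yl)benzene F4, and Miyaura borylation (B2pin2, PdCl2(dppf), KOAc, dioxane, 80 °C) gives 2-[3,4-bis(methoxymethoxy)-5-(3-methylbut-2-en-1-yl)phenyl]-4,4,5,5-tetramethyl-1,3,2-dioxaborolane F5. Rhodium-catalysed asymmetric addition of F5 to F2 (catalyst of step 10, aqueous KOH) should give (2S)-5,7-bis(methoxymethoxy)-2-[3,4-bis(methoxymethoxy)-5-(3-methylbut-2-en-1-yl)phenyl]-6-(3-methylbut-2-en-1-yl)-2,3-dihydro-4H-chromen-4-one F6. Acidic methanolysis as in step 12 then gives 19.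

Step 10. The electron-rich 5,7-dioxygenated chromone may insert too slowly, so that protodeboronation of the boronic acid or arylation of a vinyl group takes over, or enantioface discrimination may be poor. The fallback sets out from ketone 4 and aryllithium 14 (made from 13 as in step 9), builds the flavanone by the chalcone route, and returns at 17 after separation of enantiomers. Quenching 14 with DMF gives, through lithium (dimethylamino)[3-(methoxymethoxy)-4-(2-methylbut-3-en-2-yloxy)phenyl]methanolate F7, 3-(methoxymethoxy)-4-(2-methylbut-3-en-2-yloxy)benzaldehyde F8. Claisen–Schmidt condensation of F8 with 4 (KOH, EtOH, rt) gives (E)-1-[2-hydroxy-4-(methoxymethoxy)-6-(2-methylbut-3-yn-2-yloxy)phenyl]-3-[3-(methoxymethoxy)-4-(2-methylbut-3-en-2-yloxy)phenyl]prop-2-en-1-one F9. Oxa-Michael closure (NaOAc, EtOH, 70 °C) gives racemic 7-(methoxymethoxy)-2-[3-(methoxymethoxy)-4-(2-methylbut-3-en-2-yloxy)phenyl]-5-(2-methylbut-3-yn-2-yloxy)-2,3-dihydro-4H-chromen-4-one F10. Lindlar semi-hydrogenation gives racemic 7-(methoxymethoxy)-2-[3-(methoxymethoxy)-4-(2-methylbut-3-en-2-yloxy)phenyl]-5-(2-methylbut-3-en-2-yloxy)-2,3-dihydro-4H-chromen-4-one F11. Preparative chromatography on a cellulose tris(3,5-dimethylphenylcarbamate) phase then isolates the (2S)-enantiomer, 17.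

Step 2. O-alkylation of the hindered, weakly nucleophilic ortho-acyl phenoxide may be slow, while the propargyl chloride is consumed by elimination to the enyne. The fallback sets out from 2, forms the tertiary allyl ether directly by allylic substitution instead of propargylation and reduction, and returns at chromone 7. Tsuji–Trost O-allylation of 2 with tert-butyl 2-methylbut-3-en-2-yl carbonate (Pd(PPh3)4, THF, 0 °C, kinetic branched selectivity) should give 1-[2-hydroxy-4-(methoxymethoxy)-6-(2-methylbut-3-en-2-yloxy)phenyl]ethanone F12. Condensation with Me2NCH(OMe)2 at 60 °C gives (E)-3-(dimethylamino)-1-[2-hydroxy-4-(methoxymethoxy)-6-(2-methylbut-3-en-2-yloxy)phenyl]prop-2-en-1-one F13, which AcOH cyclises to 7.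

Further compounds
F1 | step 11 | 5-hydroxy-7-(methoxymethoxy)-6-(3-methylbut-2-en-1-yl)-4H-chromen-4-one | O=c1ccoc2cc(OCOC)c(CC=C(C)C)c(O)c12
F2 | step 11 | 5,7-bis(methoxymethoxy)-6-(3-methylbut-2-en-1-yl)-4H-chromen-4-one | O=c1ccoc2cc(OCOC)c(CC=C(C)C)c(OCOC)c12
F3 | step 11 | 4-bromo-2-(methoxymethoxy)-6-(3-methylbut-2-en-1-yl)phenol | COCOc1cc(Br)cc(CC=C(C)C)c1O
F4 | step 11 | 5-bromo-1,2-bis(methoxymethoxy)-3-(3-methylbut-2-en-1-yl)benzene | COCOc1cc(Br)cc(CC=C(C)C)c1OCOC
F5 | step 11 | 2-[3,4-bis(methoxymethoxy)-5-(3-methylbut-2-en-1-yl)phenyl]-4,4,5,5-tetramethyl-1,3,2-dioxaborolane | COCOc1cc(B2OC(C)(C)C(C)(C)O2)cc(CC=C(C)C)c1OCOC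
F6 | step 11 | (2S)-5,7-bis(methoxymethoxy)-2-[3,4-bis(methoxymethoxy)-5-(3-methylbut-2-en-1-yl)phenyl]-6-(3-methylbut-2-en-1-yl)-2,3-dihydro-4H-chromen-4-one | CC(C)=CCc1cc([C@@H]2CC(=O)c3c(cc(OCOC)c(CC=C(C)C)c3OCOC)O2)cc(OCOC)c1OCOC
F7 | step 10 | lithium (dimethylamino)[3-(methoxymethoxy)-4-(2-methylbut-3-en-2-yloxy)phenyl]methanolate | [Li+].CN(C)C([O-])c1ccc(OC(C)(C)C=C)c(OCOC)c1
F8 | step 10 | 3-(methoxymethoxy)-4-(2-methylbut-3-en-2-yloxy)benzaldehyde | O=Cc1ccc(OC(C)(C)C=C)c(OCOC)c1
F9 | step 10 | (E)-1-[2-hydroxy-4-(methoxymethoxy)-6-(2-methylbut-3-yn-2-yloxy)phenyl]-3-[3-(methoxymethoxy)-4-(2-methylbut-3-en-2-yloxy)phenyl]prop-2-en-1-one | C#CC(C)(C)Oc1cc(OCOC)cc(O)c1C(=O)/C=C/c1ccc(OC(C)(C)C=C)c(OCOC)c1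
F10 | step 10 | racemic 7-(methoxymethoxy)-2-[3-(methoxymethoxy)-4-(2-methylbut-3-en-2-yloxy)phenyl]-5-(2-methylbut-3-yn-2-yloxy)-2,3-dihydro-4H-chromen-4-one | C#CC(C)(C)Oc1cc(OCOC)cc2OC(CC(=O)c12)c1ccc(OC(C)(C)C=C)c(OCOC)c1
F11 | step 10 | racemic 7-(methoxymethoxy)-2-[3-(methoxymethoxy)-4-(2-methylbut-3-en-2-yloxy)phenyl]-5-(2-methylbut-3-en-2-yloxy)-2,3-dihydro-4H-chromen-4-one | C=CC(C)(C)Oc1ccc(C2CC(=O)c3c(cc(OCOC)cc3OC(C)(C)C=C)O2)cc1OCOC
F12 | step 2 | 1-[2-hydroxy-4-(methoxymethoxy)-6-(2-methylbut-3-en-2-yloxy)phenyl]ethanone | CC(=O)c1c(O)cc(OCOC)cc1OC(C)(C)C=C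
F13 | step 2 | (E)-3-(dimethylamino)-1-[2-hydroxy-4-(methoxymethoxy)-6-(2-methylbut-3-en-2-yloxy)phenyl]prop-2-en-1-one | CN(C)/C=C/C(=O)c1c(O)cc(OCOC)cc1OC(C)(C)C=C
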